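**Atom labels used in the discussion (target numbering):** C1 = CO2H; C2–C4 = chain CH2; C5 and C6 = substituted ring carbons (C5 carries the acid chain); C19 = ring CH2; C7 = CH(CH3); C8=C9 and C10=C11(CH3) = diene; C12–C14 = CH2; C15 = CH(CH3); C16 = CH2; C17≡C18–Br. The SMILES corresponds to 5R,6R,7S,15R, 8E,10E, with a trans ring. Names of intermediates use their own IUPAC locants.

## The problem

The only ring is a trans-1,2-disubstituted cyclopropane (C5, C6, C19); the rest is one chain, so the difficulty is stereochemical and positional, not topological. Three of the four stereocentres are contiguous (C5, C6, C7) and none carries a heteroatom, so hydroxyl-directed cyclopropanation or aldol logic does not leave them directly. C7 is both cyclopropylcarbinyl and allylic, so radical or cationic chemistry at that carbon opens the ring or scrambles the centre. C15 is insulated from the triad by the diene and cannot be controlled by it; it needs its own source of chirality, and any ee deficit in either half appears as a remote, hard-to-separate diastereomer. The 8E,10E diene contains a trisubstituted C10=C11 bond whose geometry must be fixed by mechanism. The 1-bromoalkyne does not survive Pd(0), organolithiums or hydride and must come last; the diene and C7 exclude strong protic acid; the acid must be masked through the organometallic steps. The enabling feature is that C7–C6–C19–C5 is a cyclopropylcarbinyl array, the closed form of a homoallyl unit C7=C6–C19–C5. Cutting the C5–C6 ring bond together with the C7–CH3 bond leaves a Z-alkenylboronate (C6=C7) and a leaving group on C5, and C5 is then simply the carbinol carbon of the C1–C5 aldehyde.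

## Retrosynthesis

**31 ⇒ 29 ⇒ 28 ⇒ 27.** The C18–Br bond and the free acid are formed last. Bromoalkyne 29 comes from terminal alkyne 28, and 28 from silylalkyne 27, so the bromoalkyne never meets a metal reagent. The tert-butyl ester is kept until the end and removed without protic acid.

**27 ⇒ 14 + 24.** The C9–C10 sp2–sp2 bond is cut. A cut at C8=C9 (olefination) would need an epimerisable α-methyl aldehyde and gives E/Z mixtures. Here each partner is a terminal alkyne derivative: hydrozirconation of 14 and carboalumination/iodination leading to 24 are both syn additions, and the Negishi coupling is stereoretentive.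

**24 ⇒ 22 ⇒ 21 ⇒ 20 ⇒ 18 ⇒ 16 ⇒ 15.** The C11–CH3 and C10–I bonds come from carboalumination of diyne 22, and the C11–C12 bond from acetylide alkylation of iodide 21. (R)-Citronellal 15 supplies C12–C17 and the 15R methyl centre unchanged. Its isopropylidene end is cut by ozonolysis to alcohol 20, and its aldehyde becomes the silyl-protected alkyne (16, 18).

**14 ⇒ 12 ⇒ 8 + 9.** The C7–C8 bond is made by a boronate 1,2-migration (Zweifel-type alkynylation with vinyl carbamate 9). C7 migrates with retention as a closed-shell nucleophile, which is the only safe way to substitute this cyclopropylcarbinyl carbon.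

**8 ⇒ 6 (via 7), the key cut.** The C5–C6 ring bond and the C7–CH3 bond are cut together. Forward, methyllithium converts alkenylboronate 6 into ate complex 7; its C6=C7 π bond displaces the C5 tosylate while methyl shifts from boron to C7. One easily set carbinol centre and one alkene geometry become three contiguous stereocentres, and boron stays on C7 as the handle for the next bond. The precursor is acyclic with a single stereocentre.

**6 ⇒ 5 ⇒ 4 ⇒ 1 + 2.** The Z-alkenylboronate comes from trans-hydroboration of alkyne 5, the tosylate from alcohol 4, and the C5–C19 bond from enantioselective propargylboration of aldehyde 1 with allenylboronate 2. The C1–C4 acid chain is already in place in 1.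

## Roads not taken

**Alternative 1:** the most obvious route. It uses the same C9–C10 cross-coupling, but builds the left half from the Roche ester (C7) by Charette asymmetric Simmons–Smith cyclopropanation of the derived E-allylic alcohol, giving cyclopropylmethanol A1. This is followed by three-carbon extension at C4 and Takai iodination at C8. The two stereo-elements are bought separately (chiral pool plus a stoichiometric chiral dioxaborolane). The directing hydroxyl sits on C4, the position that must then be homologated through cyclopropylcarbinyl halide or aldehyde chemistry. An epimerisable α-methyl aldehyde is needed. The vinyl iodide takes roughly twice as many steps as 14 does here.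

**Alternative 2:** form the C7–CH3 bond by copper-catalysed asymmetric SN2′ methylation (MeMgBr, chiral ligand) of allyl bromide A2 to give terminal alkene A3, then cross-metathesis to an alkenylboronate and Suzuki coupling. This still needs an independent enantioselective synthesis of the cyclopropane. Catalyst control at C7 must work against or with the adjacent ring centre (matched/mismatched pairs), and branched/linear selectivity is a second variable. The terminal alkene costs extra steps before it can be coupled.

**Alternative 3:** the all-carbon relative of the chosen step. Homoallylic alcohol A4 with an allylsilane terminator is activated as its triflate and closes to trans-vinylcyclopropane A5. C5 and C6 are set stereospecifically, but C7 emerges sp2. The methyl centre would have to be added afterwards across a vinylcyclopropane, where hydrometallation or radical intermediates open the ring. The boronate version sets C7 in the same event and leaves a C–B bond for the next coupling.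

Key step: step 4

Assumption: tert-butyl 5-oxopentanoate (1) is taken as a catalogue compound, and (R)-TRIP is taken to induce Re-face propargylation of aliphatic aldehydes, as in the accepted model for this catalyst class; the sense would be verified on 4 (Mosher ester) and the catalyst antipode used if needed.

## Steps

Step 1
Reactants: 1 tert-butyl 5-oxopentanoate; 2 allenylboronic acid pinacol ester
Product: 4 tert-butyl (5S)-5-hydroxyoct-7-ynoate, via O-boryl ether 3 (not isolated)
Conditions: (R)-TRIP (10 mol%), 4 Å MS, toluene, −20 °C; then H2O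
Reagents that add atoms: none
Why: Chiral-phosphoric-acid-catalysed propargylboration (SE2′ of the allenylboronate through a six-membered chair, the catalyst bridging a pinacol oxygen and the formyl hydrogen); Re-face attack should give the 5S carbinol, and the O-boryl product 3 cannot lactonise before work-up.

Step 2
Reactants: 4 tert-butyl (5S)-5-hydroxyoct-7-ynoate
Product: 5 tert-butyl (5S)-5-[(4-methylbenzenesulfonyl)oxy]oct-7-ynoate
Conditions: TsCl, Et3N, Me3N·HCl (cat.), CH2Cl2, 0 °C
Reagents that add atoms: 4-methylbenzenesulfonyl chloride, Cc1ccc(cc1)S(Cl)(=O)=O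
Why: Amine-catalysed O-sulfonylation of a secondary alcohol; the C–O bond is not touched, so C5 stays S, and the tert-butyl ester does not lactonise.

Step 3
Reactants: 5 tert-butyl (5S)-5-[(4-methylbenzenesulfonyl)oxy]oct-7-ynoate
Product: 6 tert-butyl (5S,7Z)-5-[(4-methylbenzenesulfonyl)oxy]-8-(4,4,5,5-tetramethyl-1,3,2-dioxaborolan-2-yl)oct-7-enoate
Conditions: HBpin, [Rh(cod)Cl]2 (1.5 mol%), P(i-Pr)3 (6 mol%), Et3N, cyclohexane, rt
Reagents that add atoms: pinacolborane, [H]B1OC(C)(C)C(C)(C)O1
Why: Rhodium-catalysed trans-hydroboration of a terminal alkyne (vinylidene pathway, anti-Markovnikov) puts boron on target C7 cis to the C19 methylene; this Z geometry is what becomes the 7S centre in step 4, and prior tosylation prevents the δ-hydroxy alkenylboronate from closing to a cyclic borinate.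

Step 4
Reactants: 6 tert-butyl (5S,7Z)-5-[(4-methylbenzenesulfonyl)oxy]-8-(4,4,5,5-tetramethyl-1,3,2-dioxaborolan-2-yl)oct-7-enoate
Product: 8 tert-butyl 4-[(1R,2S)-2-[(1R)-1-(4,4,5,5-tetramethyl-1,3,2-dioxaborolan-2-yl)ethyl]cyclopropyl]butanoate, via lithium alkenyl(methyl)boronate complex 7 (not isolated)
Conditions: MeLi (1.05 equiv), THF, −78 °C; then warm to rt
Reagents that add atoms: methyllithium, [Li]C
Why: Proposed new method: MeLi adds to the sp2 boron of 6 to give boronate complex 7, whose electron-rich C6=C7 π bond displaces the C5 tosylate from the rear through C6 (homoallyl-to-cyclopropylcarbinyl closure) while methyl shifts from boron to C7 antiperiplanar to the forming C5–C6 bond, so no free cyclopropylcarbinyl cation arises; the closest known reaction types are the electrophile-induced 1,2-metallate rearrangements of alkenylboronate complexes (Zweifel and conjunctive couplings, anti addition of electrophile and migrating group) and the allylsilane-terminated cyclisation of homoallylic sulfonates to trans-cyclopropanes. The ring closes in a 3-exo-tet mode at C5, the reacting π bond lying outside the new ring. C5 is set by inversion of the S sulfonate and becomes the R ring carbon. C6 is set by the alkene face that reaches C5: in the Z-boronate the bulky borate is cis to C19, so the C4 chain on C5 must point away from it and the ring closes trans. C7 follows from the Z geometry plus anti addition across C6=C7 (the E isomer would give the C7 epimer). The step needs MeLi to attack boron and not the tert-butyl ester (one equivalent at −78 °C, boron being far more electrophilic) and needs methyl, not a pinacol oxygen, to migrate; the intramolecular closure onto a secondary tosylate is expected to outrun elimination.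

Step 5
Reactants: 8 tert-butyl 4-[(1R,2S)-2-[(1R)-1-(4,4,5,5-tetramethyl-1,3,2-dioxaborolan-2-yl)ethyl]cyclopropyl]butanoate; 9 ethenyl N,N-di(propan-2-yl)carbamate
Product: 12 tert-butyl 4-[(1R,2R)-2-[(2R)-3-{[di(propan-2-yl)carbamoyl]oxy}but-3-en-2-yl]cyclopropyl]butanoate, via boronate complex 10 (not isolated), via β-iodo boronic ester 11 (not isolated)
Conditions: 9, s-BuLi, TMEDA, THF, −78 °C; add 8; then I2, MeOH, −78 °C; NaOMe, −78 °C to rt
Reagents that add atoms: none
Why: Zweifel-type olefination of a secondary boronic ester with α-lithiated vinyl carbamate: complex 10, iodine-induced 1,2-migration of C7 with retention to 11, then anti elimination of boron and iodide; C7 keeps its configuration because it migrates as a closed-shell nucleophile and never becomes a cyclopropylcarbinyl radical or cation.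

Step 6
Reactants: 12 tert-butyl 4-[(1R,2R)-2-[(2R)-3-{[di(propan-2-yl)carbamoyl]oxy}but-3-en-2-yl]cyclopropyl]butanoate
Product: 14 tert-butyl 4-[(1R,2R)-2-[(2R)-but-3-yn-2-yl]cyclopropyl]butanoate, via dilithium acetylide enolate 13 (not isolated)
Conditions: LDA (3.5 equiv), THF, −78 to 0 °C; then H2O
Reagents that add atoms: none
Why: Base-induced β-elimination of lithium carbamate from the enol carbamate (second stage of the stereospecific alkynylation of boronic esters); the ester rests as its enolate and the alkyne as its acetylide (13) until the quench, and the propargylic C7–H of an acetylide is not acidic enough to epimerise.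

Step 7
Reactants: 15 (R)-citronellal
Product: 16 (4R)-4,8-dimethylnon-7-en-1-yne
Conditions: dimethyl (1-diazo-2-oxopropyl)phosphonate, K2CO3, MeOH, 0 °C to rt
Reagents that add atoms: dimethyl (1-diazo-2-oxopropyl)phosphonate, COP(=O)(OC)C(=[N+]=[N-])C(C)=O
Why: Ohira–Bestmann (Seyferth–Gilbert) homologation of the aldehyde to the terminal alkyne; the methyl centre is β to the carbonyl and cannot epimerise under carbonate.

Step 8
Reactants: 16 (4R)-4,8-dimethylnon-7-en-1-yne
Product: 18 [(4R)-4,8-dimethylnon-7-en-1-yn-1-yl]tri(propan-2-yl)silane, via lithium acetylide 17 (not isolated)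
Conditions: n-BuLi, THF, −78 °C; TIPSOTf, −78 °C to rt
Reagents that add atoms: triisopropylsilyl trifluoromethanesulfonate, CC(C)[Si](C(C)C)(C(C)C)OS(=O)(=O)C(F)(F)F
Why: Deprotonation and C-silylation of the terminal alkyne; the TIPS group masks the future bromoalkyne terminus through ozonolysis, acetylide alkylation, carbometallation and cross-coupling.

Step 9
Reactants: 18 [(4R)-4,8-dimethylnon-7-en-1-yn-1-yl]tri(propan-2-yl)silane
Product: 20 (4R)-4-methyl-7-[tri(propan-2-yl)silyl]hept-6-yn-1-ol, via aldehyde 19 (not isolated)
Conditions: O3, CH2Cl2/MeOH, −78 °C (Sudan III end point); then NaBH4, −78 °C to rt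
Reagents that add atoms: ozone, [O-][O+]=O
Why: Chemoselective ozonolysis of the electron-rich trisubstituted alkene beside a hindered silylalkyne (alkenes react far faster), with reductive work-up straight to the primary alcohol.

Step 10
Reactants: 20 (4R)-4-methyl-7-[tri(propan-2-yl)silyl]hept-6-yn-1-ol
Product: 21 [(4R)-7-iodo-4-methylhept-1-yn-1-yl]tri(propan-2-yl)silane
Conditions: I2, PPh3, imidazole, CH2Cl2, 0 °C to rt
Reagents that add atoms: iodine, II
Why: Appel-type iodination of a primary alcohol under neutral conditions; C15 is remote and unaffected.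

Step 11
Reactants: 21 [(4R)-7-iodo-4-methylhept-1-yn-1-yl]tri(propan-2-yl)silane
Product: 22 [(4R)-4-methylnona-1,8-diyn-1-yl]tri(propan-2-yl)silane
Conditions: LiC≡CH·H2NCH2CH2NH2, DMSO, rt
Reagents that add atoms: lithium acetylide–ethylenediamine complex, [Li]C#C.NCCN
Why: SN2 alkylation of lithium acetylide by a primary iodide in a dipolar aprotic solvent forms the C11–C12 bond; the TIPS-alkyne is inert to the base and keeps the two alkynes differentiated.

Step 12
Reactants: 22 [(4R)-4-methylnona-1,8-diyn-1-yl]tri(propan-2-yl)silane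
Product: 24 [(4R,8E)-9-iodo-4,8-dimethylnon-8-en-1-yn-1-yl]tri(propan-2-yl)silane, via alkenyl(dimethyl)alane 23 (not isolated)
Conditions: Me3Al, Cp2ZrCl2 (25 mol%), CH2Cl2, rt; then I2, THF, −30 to 0 °C
Reagents that add atoms: trimethylaluminium, C[Al](C)C; iodine, II
Why: Negishi zirconium-catalysed carboalumination: syn addition of Me–Al across the terminal alkyne (methyl to C11, aluminium to C10) fixes the 10E geometry, and iodinolysis of 23 is stereoretentive; the hindered internal silylalkyne does not react.

Step 13
Reactants: 14 tert-butyl 4-[(1R,2R)-2-[(2R)-but-3-yn-2-yl]cyclopropyl]butanoate; 24 [(4R,8E)-9-iodo-4,8-dimethylnon-8-en-1-yn-1-yl]tri(propan-2-yl)silane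
Product: 27 tert-butyl 4-[(1R,2R)-2-[(2S,3E,5E,10R)-6,10-dimethyl-13-[tri(propan-2-yl)silyl]trideca-3,5-dien-12-yn-2-yl]cyclopropyl]butanoate, via alkenylzirconocene 25 (not isolated), via alkenylzinc chloride 26 (not isolated)
Conditions: Cp2Zr(H)Cl, THF, rt; ZnCl2, 0 °C; then 24, Pd(PPh3)4 (5 mol%), rt
Reagents that add atoms: none
Why: Hydrozirconation (syn, zirconium to terminal C9) gives E-alkenylzirconocene 25; transmetallation to zinc (26) and Negishi coupling with 24 form the C9–C10 bond with retention at both sp2 carbons, hence the 8E,10E diene; C7 and the tert-butyl ester are not touched.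

Step 14
Reactants: 27 tert-butyl 4-[(1R,2R)-2-[(2S,3E,5E,10R)-6,10-dimethyl-13-[tri(propan-2-yl)silyl]trideca-3,5-dien-12-yn-2-yl]cyclopropyl]butanoate
Product: 28 tert-butyl 4-[(1R,2R)-2-[(2S,3E,5E,10R)-6,10-dimethyltrideca-3,5-dien-12-yn-2-yl]cyclopropyl]butanoate
Conditions: TBAF, THF, 0 °C to rt
Reagents that add atoms: none
Why: Fluoride-induced C–Si cleavage of the silylalkyne; ester, diene and cyclopropane are inert to TBAF.

Step 15
Reactants: 28 tert-butyl 4-[(1R,2R)-2-[(2S,3E,5E,10R)-6,10-dimethyltrideca-3,5-dien-12-yn-2-yl]cyclopropyl]butanoate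
Product: 29 tert-butyl 4-[(1R,2R)-2-[(2S,3E,5E,10R)-13-bromo-6,10-dimethyltrideca-3,5-dien-12-yn-2-yl]cyclopropyl]butanoate
Conditions: NBS (1.05 equiv), AgNO3 (10 mol%), acetone, 0 °C, dark
Reagents that add atoms: N-bromosuccinimide, BrN1C(=O)CCC1=O
Why: Silver-catalysed bromination of the terminal alkyne through the silver acetylide, which should react with NBS much faster than the diene does; one equivalent, low temperature and exclusion of light limit ionic or radical attack on the diene.

Step 16
Reactants: 29 tert-butyl 4-[(1R,2R)-2-[(2S,3E,5E,10R)-13-bromo-6,10-dimethyltrideca-3,5-dien-12-yn-2-yl]cyclopropyl]butanoate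
Product: 31 4-[(1R,2R)-2-[(2S,3E,5E,10R)-13-bromo-6,10-dimethyltrideca-3,5-dien-12-yn-2-yl]cyclopropyl]butanoic acid, via trimethylsilyl ester 30 (not isolated)
Conditions: TMSOTf, 2,6-lutidine, CH2Cl2, 0 °C; then pH 5 aqueous buffer
Reagents that add atoms: none
Why: Silyl-triflate-mediated cleavage of the tert-butyl ester under buffered, non-protic conditions (loss of isobutene from the O-silylated ester), then hydrolysis of silyl ester 30; chosen over TFA to spare the diene and the allylic, cyclopropylcarbinyl C7.

## Compound list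

1 | tert-butyl 5-oxopentanoate | O=CCCCC(=O)OC(C)(C)C | starting material
2 | allenylboronic acid pinacol ester (4,4,5,5-tetramethyl-2-(propa-1,2-dien-1-yl)-1,3,2-dioxaborolane) | C=C=CB1OC(C)(C)C(C)(C)O1 | starting material
3 | tert-butyl (5S)-5-[(4,4,5,5-tetramethyl-1,3,2-dioxaborolan-2-yl)oxy]oct-7-ynoate | C#CC[C@@H](OB1OC(C)(C)C(C)(C)O1)CCCC(=O)OC(C)(C)C | intermediate
4 | tert-butyl (5S)-5-hydroxyoct-7-ynoate | C#CC[C@@H](O)CCCC(=O)OC(C)(C)C | intermediate
5 | tert-butyl (5S)-5-[(4-methylbenzenesulfonyl)oxy]oct-7-ynoate | C#CC[C@@H](OS(=O)(=O)c1ccc(C)cc1)CCCC(=O)OC(C)(C)C | intermediate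
6 | tert-butyl (5S,7Z)-5-[(4-methylbenzenesulfonyl)oxy]-8-(4,4,5,5-tetramethyl-1,3,2-dioxaborolan-2-yl)oct-7-enoate | CC1(C)OB(OC1(C)C)/C=C\C[C@@H](OS(=O)(=O)c2ccc(C)cc2)CCCC(=O)OC(C)(C)C | intermediate
7 | lithium B-methyl boronate complex of 6 | [Li+].C[B-]1(OC(C)(C)C(C)(C)O1)/C=C\C[C@@H](OS(=O)(=O)c2ccc(C)cc2)CCCC(=O)OC(C)(C)C | intermediate
8 | tert-butyl 4-[(1R,2S)-2-[(1R)-1-(4,4,5,5-tetramethyl-1,3,2-dioxaborolan-2-yl)ethyl]cyclopropyl]butanoate | CC1(C)OB(OC1(C)C)[C@H](C)[C@@H]2C[C@H]2CCCC(=O)OC(C)(C)C | intermediate
9 | ethenyl N,N-di(propan-2-yl)carbamate | C=COC(=O)N(C(C)C)C(C)C | starting material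
10 | lithium boronate complex of 8 with the 1-(carbamoyloxy)ethenyl group on boron | [Li+].C=C(OC(=O)N(C(C)C)C(C)C)[B-]1(OC(C)(C)C(C)(C)O1)[C@H](C)[C@@H]2C[C@H]2CCCC(=O)OC(C)(C)C | intermediate
11 | β-iodo boronic ester (both epimers at the carbamate-bearing carbon) | ICC(OC(=O)N(C(C)C)C(C)C)(B1OC(C)(C)C(C)(C)O1)[C@H](C)[C@@H]2C[C@H]2CCCC(=O)OC(C)(C)C | intermediate
12 | tert-butyl 4-[(1R,2R)-2-[(2R)-3-{[di(propan-2-yl)carbamoyl]oxy}but-3-en-2-yl]cyclopropyl]butanoate | C=C(OC(=O)N(C(C)C)C(C)C)[C@H](C)[C@@H]1C[C@H]1CCCC(=O)OC(C)(C)C | intermediate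
13 | dilithium salt of 14 (acetylide and ester enolate) | [Li+].[Li+].[C-]#C[C@H](C)[C@@H]1C[C@H]1CCC=C([O-])OC(C)(C)C | intermediate
14 | tert-butyl 4-[(1R,2R)-2-[(2R)-but-3-yn-2-yl]cyclopropyl]butanoate | C#C[C@H](C)[C@@H]1C[C@H]1CCCC(=O)OC(C)(C)C | intermediate
15 | (R)-citronellal, (3R)-3,7-dimethyloct-6-enal | CC(C)=CCC[C@@H](C)CC=O | starting material
16 | (4R)-4,8-dimethylnon-7-en-1-yne | CC(C)=CCC[C@@H](C)CC#C | intermediate
17 | lithium acetylide of 16 | CC(C)=CCC[C@@H](C)CC#C[Li] | intermediate
18 | [(4R)-4,8-dimethylnon-7-en-1-yn-1-yl]tri(propan-2-yl)silane | CC(C)=CCC[C@@H](C)CC#C[Si](C(C)C)(C(C)C)C(C)C | intermediate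
19 | (4R)-4-methyl-7-[tri(propan-2-yl)silyl]hept-6-ynal | O=CCC[C@@H](C)CC#C[Si](C(C)C)(C(C)C)C(C)C | intermediate
20 | (4R)-4-methyl-7-[tri(propan-2-yl)silyl]hept-6-yn-1-ol | OCCC[C@@H](C)CC#C[Si](C(C)C)(C(C)C)C(C)C | intermediate
21 | [(4R)-7-iodo-4-methylhept-1-yn-1-yl]tri(propan-2-yl)silane | ICCC[C@@H](C)CC#C[Si](C(C)C)(C(C)C)C(C)C | intermediate
22 | [(4R)-4-methylnona-1,8-diyn-1-yl]tri(propan-2-yl)silane | C#CCCC[C@@H](C)CC#C[Si](C(C)C)(C(C)C)C(C)C | intermediate
23 | dimethyl[(1E,6R)-2,6-dimethyl-9-[tri(propan-2-yl)silyl]non-1-en-8-yn-1-yl]alumane | C/C(=C\[Al](C)C)CCC[C@@H](C)CC#C[Si](C(C)C)(C(C)C)C(C)C | intermediate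
24 | [(4R,8E)-9-iodo-4,8-dimethylnon-8-en-1-yn-1-yl]tri(propan-2-yl)silane | C/C(=C\I)CCC[C@@H](C)CC#C[Si](C(C)C)(C(C)C)C(C)C | intermediate
25 | (E)-alkenyl(chloro)zirconocene from 14 | Cl[Zr](C1C=CC=C1)(C2C=CC=C2)/C=C/[C@H](C)[C@@H]3C[C@H]3CCCC(=O)OC(C)(C)C | intermediate
26 | (E)-alkenylzinc chloride from 25 | Cl[Zn]/C=C/[C@H](C)[C@@H]1C[C@H]1CCCC(=O)OC(C)(C)C | intermediate
27 | tert-butyl 4-[(1R,2R)-2-[(2S,3E,5E,10R)-6,10-dimethyl-13-[tri(propan-2-yl)silyl]trideca-3,5-dien-12-yn-2-yl]cyclopropyl]butanoate | C/C(=C\C=C\[C@H](C)[C@@H]1C[C@H]1CCCC(=O)OC(C)(C)C)CCC[C@@H](C)CC#C[Si](C(C)C)(C(C)C)C(C)C | intermediate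
28 | tert-butyl 4-[(1R,2R)-2-[(2S,3E,5E,10R)-6,10-dimethyltrideca-3,5-dien-12-yn-2-yl]cyclopropyl]butanoate | C/C(=C\C=C\[C@H](C)[C@@H]1C[C@H]1CCCC(=O)OC(C)(C)C)CCC[C@@H](C)CC#C | intermediate
29 | tert-butyl 4-[(1R,2R)-2-[(2S,3E,5E,10R)-13-bromo-6,10-dimethyltrideca-3,5-dien-12-yn-2-yl]cyclopropyl]butanoate | C/C(=C\C=C\[C@H](C)[C@@H]1C[C@H]1CCCC(=O)OC(C)(C)C)CCC[C@@H](C)CC#CBr | intermediate
30 | trimethylsilyl ester of 31 | C/C(=C\C=C\[C@H](C)[C@@H]1C[C@H]1CCCC(=O)O[Si](C)(C)C)CCC[C@@H](C)CC#CBr | intermediate
31 | 4-[(1R,2R)-2-[(2S,3E,5E,10R)-13-bromo-6,10-dimethyltrideca-3,5-dien-12-yn-2-yl]cyclopropyl]butanoic acid | C/C(=C\C=C\[C@H](C)[C@@H]1C[C@H]1CCCC(=O)O)CCC[C@@H](C)CC#CBr | target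

## Step count and least certain steps

Total: 16 steps. Longest linear sequence: 10 steps (steps 1–6 or 7–12, then 13–16).

**Step 4 (key step, proposed new method).** What may go wrong: attack of MeLi on the ester instead of boron; ring closure of the borate onto the secondary sulfonate too slow, so that elimination of the tosylate or protodeboronation on work-up takes over; migration of a pinacol oxygen in place of methyl; incomplete trans selectivity in the closure. Fallback with known chemistry, setting out from 1 and returning at 8: sulfonium-ylide epoxidation of 1 gives racemic tert-butyl 4-(oxiran-2-yl)butanoate F1. Hydrolytic kinetic resolution with the (salen)Co enantiomer that leaves the S epoxide gives tert-butyl 4-[(2S)-oxiran-2-yl]butanoate F2. Wadsworth–Emmons cyclopropanation of F2 with the anion of triethyl phosphonoacetate (hot DME/toluene; inversion at C5, trans closure) gives the cyclopropane diester F3. Selective saponification of the ethyl ester gives acid F4, which is converted to its N-hydroxyphthalimide ester F5. Nickel-catalysed decarboxylative borylation (B2pin2) gives cyclopropylboronate F6, the ring radical recombining trans to the C5 chain. Reagent-controlled one-carbon homologation of F6 with (S)-1-lithioethyl 2,4,6-triisopropylbenzoate (s-BuLi/(−)-sparteine; retention at the carbenoid on borylation, inversion on migration) then sets C7 and delivers 8. This is longer and sets the ring and C7 in separate operations, but every step has close precedent.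

**Step 1.** What may go wrong: only moderate enantioselectivity with an unbranched aliphatic aldehyde, which would surface later as a remote diastereomer of 27; a facial sense opposite to the assumed one; lactonisation of the δ-hydroxy ester on work-up. Fallback, setting out from 1 and returning at 4: the S epoxide F2 (made from 1 via F1 as described above) is opened at its terminal carbon with lithium (trimethylsilyl)acetylide and BF3·OEt2 at −78 °C to give tert-butyl (5S)-5-hydroxy-8-(trimethylsilyl)oct-7-ynoate F7, and K2CO3/MeOH removes the silyl group to give 4 in the enantiopurity of the resolved epoxide.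

**Step 3.** What may go wrong: erosion of Z selectivity (any E isomer is carried through step 4 into the C7 epimer), competing ordinary cis-hydroboration, alkyne oligomerisation on rhodium. Fallback, setting out from 5 and returning at 6: iodination of the alkyne (NIS, cat. AgNO3) gives iodoalkyne F8. Diimide reduction (2-nitrobenzenesulfonylhydrazide, Et3N) gives the Z-iodoalkene F9. Stereoretentive palladium-catalysed borylation with B2pin2 (PdCl2(PPh3)2, KOPh, toluene, 50 °C) gives 6 with the geometry fixed by the cis reduction.

**Steps 5 and 6.** What may go wrong: slow or reversible boronate-complex formation at the hindered secondary cyclopropylcarbinyl boron, so that iodine consumes the vinyllithium instead; condensation of the ester enolate under excess LDA in step 6. Fallback, setting out from 8 and returning at 14: Matteson one-carbon homologation (BrCH2Cl, n-BuLi, −78 °C) gives the primary boronate F10. Oxidation (NaBO3·4H2O) gives alcohol F11 and Dess–Martin oxidation gives aldehyde F12. Ohira–Bestmann homologation under the mildest carbonate conditions gives 14, the concern in that variant being epimerisation of the α-methyl aldehyde.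

**Step 15.** What may go wrong: electrophilic bromination of the electron-rich trisubstituted diene in competition with the silver acetylide. Fallback, setting out from 28 and returning at 29: reverse the polarity of the halogenation by treating 28 with CBr4, powdered KOH and 18-crown-6 in a hydrocarbon solvent, where the acetylide attacks bromine of CBr4 and no electrophilic brominating agent is present; no new compound is involved.

## Further compounds

F1 | step 4 | tert-butyl 4-(oxiran-2-yl)butanoate (racemic) | C1OC1CCCC(=O)OC(C)(C)C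
F2 | step 4 | tert-butyl 4-[(2S)-oxiran-2-yl]butanoate | C1O[C@H]1CCCC(=O)OC(C)(C)C
F3 | step 4 | ethyl (1R,2R)-2-[4-(tert-butoxy)-4-oxobutyl]cyclopropane-1-carboxylate | CCOC(=O)[C@@H]1C[C@H]1CCCC(=O)OC(C)(C)C
F4 | step 4 | (1R,2R)-2-[4-(tert-butoxy)-4-oxobutyl]cyclopropane-1-carboxylic acid | OC(=O)[C@@H]1C[C@H]1CCCC(=O)OC(C)(C)C
F5 | step 4 | 1,3-dioxoisoindolin-2-yl (1R,2R)-2-[4-(tert-butoxy)-4-oxobutyl]cyclopropane-1-carboxylate | O=C(ON1C(=O)c2ccccc2C1=O)[C@@H]3C[C@H]3CCCC(=O)OC(C)(C)C
F6 | step 4 | tert-butyl 4-[(1R,2R)-2-(4,4,5,5-tetramethyl-1,3,2-dioxaborolan-2-yl)cyclopropyl]butanoate | CC1(C)OB(OC1(C)C)[C@@H]2C[C@H]2CCCC(=O)OC(C)(C)C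
F7 | step 1 | tert-butyl (5S)-5-hydroxy-8-(trimethylsilyl)oct-7-ynoate | C[Si](C)(C)C#CC[C@@H](O)CCCC(=O)OC(C)(C)C
F8 | step 3 | tert-butyl (5S)-8-iodo-5-[(4-methylbenzenesulfonyl)oxy]oct-7-ynoate | IC#CC[C@@H](OS(=O)(=O)c1ccc(C)cc1)CCCC(=O)OC(C)(C)C
F9 | step 3 | tert-butyl (5S,7Z)-8-iodo-5-[(4-methylbenzenesulfonyl)oxy]oct-7-enoate | I/C=C\C[C@@H](OS(=O)(=O)c1ccc(C)cc1)CCCC(=O)OC(C)(C)C
F10 | step 5 | tert-butyl 4-[(1R,2S)-2-[(2S)-1-(4,4,5,5-tetramethyl-1,3,2-dioxaborolan-2-yl)propan-2-yl]cyclopropyl]butanoate | CC1(C)OB(OC1(C)C)C[C@H](C)[C@@H]2C[C@H]2CCCC(=O)OC(C)(C)C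
F11 | step 5 | tert-butyl 4-[(1R,2R)-2-[(2R)-1-hydroxypropan-2-yl]cyclopropyl]butanoate | OC[C@H](C)[C@@H]1C[C@H]1CCCC(=O)OC(C)(C)C
F12 | step 5 | tert-butyl 4-[(1R,2R)-2-[(2R)-1-oxopropan-2-yl]cyclopropyl]butanoate | O=C[C@H](C)[C@@H]1C[C@H]1CCCC(=O)OC(C)(C)C
F0 | step 15 | none | none
A1 | alternative 1 | {(1R,2S)-2-[(2R)-1-[(4-methoxyphenyl)methoxy]propan-2-yl]cyclopropyl}methanol | COc1ccc(COC[C@H](C)[C@@H]2C[C@H]2CO)cc1
A2 | alternative 2 | tert-butyl 4-[(1R,2R)-2-[(1E)-3-bromoprop-1-en-1-yl]cyclopropyl]butanoate | BrC/C=C/[C@@H]1C[C@H]1CCCC(=O)OC(C)(C)C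
A3 | alternative 2 | tert-butyl 4-[(1R,2R)-2-[(2S)-but-3-en-2-yl]cyclopropyl]butanoate | C=C[C@H](C)[C@@H]1C[C@H]1CCCC(=O)OC(C)(C)C
A4 | alternative 3 | tert-butyl (5S,7Z)-5-hydroxy-9-(trimethylsilyl)non-7-enoate | C[Si](C)(C)C/C=C\C[C@@H](O)CCCC(=O)OC(C)(C)C
A5 | alternative 3 | tert-butyl 4-[(1R,2S)-2-ethenylcyclopropyl]butanoate | C=C[C@@H]1C[C@H]1CCCC(=O)OC(C)(C)C
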